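## Retrosynthetic overview
1. The last bond made is central aryl C–C(quinone methide). It is cut into a hindered aryl chloride (electrophilic carbon) and the phenylogous acyl anion O=C6H4=C(−)Ph. The reagent for this anion is 4-hydroxybenzophenone N-tosylhydrazone (diazoalkane, then palladium carbene), so the bond and the quinone methide form in one operation without protecting groups.
2. The aryl chloride comes from 1,3-dibromo-2-chloro-4-methylbenzene. The alkyne is set by Sonogashira coupling at the hindered C–Br and the biaryl by Suzuki coupling at the open C–Br.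
3. The trihalide comes from 2,4-dibromotoluene by deprotonation between the two bromines and a Cl+ quench.
4. Rings: all four six-membered rings are bought as arenes and none is built. The cyclohexadienone ring arises in the last step by dearomatisation of the phenol ring of the benzophenone.

Assumption: the SMILES holds no stereocentre, no E/Z-stereogenic double bond (the cyclohexadienone ring is symmetric about the exocyclic C=C) and no specified axis. The compound is therefore made as drawn, and no stereocontrolling step is needed.

## Route

Step 1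
Reactants: 1 2,4-dibromotoluene
Product: 3 1,3-dibromo-2-chloro-4-methylbenzene, via aryllithium 2 (not isolated)
Conditions: LiN(iPr)2 (1.05 equiv), THF, −78 °C, 1 h; then C2Cl6 (1.2 equiv), −78 °C to rt
Reagents that add atoms: hexachloroethane, ClC(Cl)(Cl)C(Cl)(Cl)Cl
Why: Deprotonative ortho-lithiation removes the ring proton flanked by two bromines, which is by far the most acidic; the doubly halogen-flanked aryllithium 2 is the thermodynamic sink (no halogen dance) and holds at −78 °C, and halophilic attack on C2Cl6 delivers Cl+; no stereocentre is formed.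

Step 2
Reactants: 3 1,3-dibromo-2-chloro-4-methylbenzene; 4 4-hydroxyphenylboronic acid
Product: 5 3'-bromo-2'-chloro-4'-methylbiphenyl-4-ol
Conditions: 4 (1.0 equiv), Pd(PPh3)4 (3 mol %), Na2CO3 (3 equiv), 1,4-dioxane/H2O 4:1, 80 °C
Reagents that add atoms: none
Why: In this site-selective Suzuki–Miyaura coupling, oxidative addition prefers the C–Br bond with one ortho substituent (Cl and H as neighbours) over the one between Cl and CH3; C–Cl is inert to Pd(PPh3)4 and the free phenol is carried as its phenoxide.

Step 3
Reactants: 5 3'-bromo-2'-chloro-4'-methylbiphenyl-4-ol; 6 4-ethynylphenol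
Product: 7 2'-chloro-3'-[(4-hydroxyphenyl)ethynyl]-4'-methylbiphenyl-4-ol
Conditions: PdCl2(PPh3)2 (5 mol %), CuI (5 mol %), Et3N/DMF 1:1, 90 °C, argon, slow addition of 6 (1.4 equiv)
Reagents that add atoms: none
Why: In this Sonogashira coupling the remaining C–Br is hindered but inductively activated by the ortho chlorine, the slim copper acetylide reaches it, the triphenylphosphine catalyst leaves C–Cl alone, and phenols are tolerated under amine base.

Step 4
Reactants: 8 4-hydroxybenzophenone; 9 p-toluenesulfonohydrazide
Product: 10 N'-[(4-hydroxyphenyl)(phenyl)methylidene]-4-methylbenzenesulfonohydrazide (E/Z mixture)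
Conditions: TsOH·H2O (5 mol %), EtOH, reflux, 16 h; product crystallises on cooling
Reagents that add atoms: none
Why: Acid-catalysed hydrazone condensation is driven by crystallisation of the product, and the C=N geometry does not matter because both isomers give the same diazoalkane.

Step 5
Reactants: 7 2'-chloro-3'-[(4-hydroxyphenyl)ethynyl]-4'-methylbiphenyl-4-ol; 10 N'-[(4-hydroxyphenyl)(phenyl)methylidene]-4-methylbenzenesulfonohydrazide
Product: 13 selaginellin A, via diazoalkane 11 (not isolated), via triarylmethylpalladium chloride 12 (not isolated)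
Conditions: 10 (1.5 equiv), Pd2(dba)3 (2.5 mol %), XPhos (10 mol %), LiOtBu (6 equiv), 1,4-dioxane, 110 °C; aq NH4Cl work-up (no strong acid)
Reagents that add atoms: none
Why: Proposed new method: this is a Barluenga-type palladium carbene cross-coupling in which the carbonyl carbon of 8, normally an electrophile, acts as the nucleophilic diazo carbon of 11 (a phenylogous acyl anion equivalent) and is joined to the equally electrophilic C–Cl carbon of 7: LiOtBu converts 10 into 11 (Bamford–Stevens), zerovalent palladium inserts into C–Cl, 11 binds to the divalent arylpalladium with loss of N2, the aryl group migrates to the carbene carbon to give 12, and because 12 has no β-hydrogen its para-phenoxide expels zerovalent palladium and chloride (a vinylogous β-elimination, known stoichiometrically for 4-oxidobenzylpalladium halides) to give the quinone methide directly; the closest known reactions are the tosylhydrazone/aryl halide olefination and the reductive tosylhydrazone/aryl bromide synthesis of triarylmethanes, and no stereocentre is created.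

## Compound list
1 | 2,4-dibromotoluene | Cc1ccc(Br)cc1Br | starting material
2 | 2,6-dibromo-3-methylphenyllithium | [Li]c1c(Br)ccc(C)c1Br | intermediate
3 | 1,3-dibromo-2-chloro-4-methylbenzene | Cc1ccc(Br)c(Cl)c1Br | intermediate
4 | 4-hydroxyphenylboronic acid | OB(O)c1ccc(O)cc1 | starting material
5 | 3'-bromo-2'-chloro-4'-methylbiphenyl-4-ol | Cc1ccc(-c2ccc(O)cc2)c(Cl)c1Br | intermediate
6 | 4-ethynylphenol | C#Cc1ccc(O)cc1 | starting material
7 | 2'-chloro-3'-[(4-hydroxyphenyl)ethynyl]-4'-methylbiphenyl-4-ol | Cc1ccc(-c2ccc(O)cc2)c(Cl)c1C#Cc1ccc(O)cc1 | intermediate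
8 | 4-hydroxybenzophenone | O=C(c1ccccc1)c1ccc(O)cc1 | starting material
9 | p-toluenesulfonohydrazide | Cc1ccc(cc1)S(=O)(=O)NN | starting material
10 | N'-[(4-hydroxyphenyl)(phenyl)methylidene]-4-methylbenzenesulfonohydrazide | Cc1ccc(cc1)S(=O)(=O)NN=C(c1ccccc1)c1ccc(O)cc1 | intermediate
11 | 4-[diazo(phenyl)methyl]phenol (lithium phenoxide in the flask) | [N-]=[N+]=C(c1ccccc1)c1ccc(O)cc1 | intermediate
12 | chloro[{4'-hydroxy-3-[(4-hydroxyphenyl)ethynyl]-4-methylbiphenyl-2-yl}(4-hydroxyphenyl)(phenyl)methyl]palladium, divalent palladium, XPhos omitted, racemic transient | Cc1ccc(-c2ccc(O)cc2)c(C([Pd]Cl)(c2ccccc2)c2ccc(O)cc2)c1C#Cc1ccc(O)cc1 | intermediate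
13 | selaginellin A, 4-[{4'-hydroxy-3-[(4-hydroxyphenyl)ethynyl]-4-methylbiphenyl-2-yl}(phenyl)methylidene]cyclohexa-2,5-dien-1-one | Cc1ccc(-c2ccc(O)cc2)c(C(=C2C=CC(=O)C=C2)c2ccccc2)c1C#Cc1ccc(O)cc1 | target

## Count and risks
Total steps: 5. Longest linear sequence: 4 (steps 1, 2, 3, 5).

**Step 5 (highest risk).**
- What can go wrong: the chloride is di-ortho-substituted and electron-rich as its bis-phenoxide, and the diaryl carbene is bulky. The electron-rich diazoalkane 11 can be protonated or form the azine. Intermediate 12 could palladate the neighbouring aryl ring and close to a 9,9-diarylfluorene.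
- Fallback, from aryllithium 2 back to 13: the carbene coupling is moved to the front of the route and onto an iodide. Aryllithium 2 is quenched with I2 instead of C2Cl6 to give 1,3-dibromo-2-iodo-4-methylbenzene F1. Its C–I bond adds to Pd(PPh3)4 at 70–80 °C, with no phenoxide on the electrophile and no neighbouring aryl ring to palladate. Coupling with 10 (LiOtBu, dioxane) by way of 11 gives 4-[(2,6-dibromo-3-methylphenyl)(phenyl)methylidene]cyclohexa-2,5-dien-1-one F2. The fully substituted quinone methide withstands aqueous carbonate and amine, because any 1,6-adduct reverts. Suzuki coupling with 4 at the bromide next to C–H then gives 4-[(3-bromo-4'-hydroxy-4-methylbiphenyl-2-yl)(phenyl)methylidene]cyclohexa-2,5-dien-1-one F3. Sonogashira coupling of the last bromide with 6 gives 13.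

**Step 3.**
- What can go wrong: the bromide is di-ortho-substituted and needs heat, while 6 is prone to Glaser coupling and polymerisation.
- Fallback, from 5 back to 7: the alkyne is built in two stages with the partner roles reversed. Compound 5 is coupled with an excess of the small, robust trimethylsilylacetylene (PdCl2(PPh3)2, CuI, Et3N, sealed tube, 90 °C). This gives 2'-chloro-4'-methyl-3'-[(trimethylsilyl)ethynyl]biphenyl-4-ol F4. K2CO3 in MeOH then frees 2'-chloro-3'-ethynyl-4'-methylbiphenyl-4-ol F5. This hindered but stable terminal alkyne is coupled at room temperature with the unhindered 4-iodophenol to give 7.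

**Step 2.**
- What can go wrong: site selection rests on sterics alone, so some coupling at the wrong bromide or double coupling is possible.
- Fallback, from boronic acid 4 back to 5: steric discrimination is replaced by halogen discrimination. Commercial 2-bromo-4-iodotoluene is deprotonated between its halogens (LiN(iPr)2, THF, −78 °C) to 2-bromo-6-iodo-3-methylphenyllithium F6. Quenching with C2Cl6 gives 2-bromo-3-chloro-4-iodo-1-methylbenzene F7. Boronic acid 4 then couples only at C–I (Pd(PPh3)4, Na2CO3, 50 °C) to give 5, with iodide, bromide and chloride addressed strictly in that order along the route.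

## Further compounds
F1 | step 5 | 1,3-dibromo-2-iodo-4-methylbenzene | Cc1ccc(Br)c(I)c1Br
F2 | step 5 | 4-[(2,6-dibromo-3-methylphenyl)(phenyl)methylidene]cyclohexa-2,5-dien-1-one | Cc1ccc(Br)c(C(=C2C=CC(=O)C=C2)c2ccccc2)c1Br
F3 | step 5 | 4-[(3-bromo-4'-hydroxy-4-methylbiphenyl-2-yl)(phenyl)methylidene]cyclohexa-2,5-dien-1-one | Cc1ccc(-c2ccc(O)cc2)c(C(=C2C=CC(=O)C=C2)c2ccccc2)c1Br
F4 | step 3 | 2'-chloro-4'-methyl-3'-[(trimethylsilyl)ethynyl]biphenyl-4-ol | Cc1ccc(-c2ccc(O)cc2)c(Cl)c1C#C[Si](C)(C)C
F5 | step 3 | 2'-chloro-3'-ethynyl-4'-methylbiphenyl-4-ol | Cc1ccc(-c2ccc(O)cc2)c(Cl)c1C#C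
F6 | step 2 | 2-bromo-6-iodo-3-methylphenyllithium | [Li]c1c(I)ccc(C)c1Br
F7 | step 2 | 2-bromo-3-chloro-4-iodo-1-methylbenzene | Cc1ccc(I)c(Cl)c1Br
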